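## Structural features

The target is an achiral flavone: a 4H-chromen-4-one in which ring A (benzo) and ring C (pyranone) share the C4a–C8a bond, and C2 carries the 3,4-dimethoxyphenyl ring B. Ring A is fully substituted, with methoxy groups on C5, C6 and C8, a free hydroxyl on C7, and the fusion atoms C4a and C8a; counting C8a with O1, five contiguous ring carbons bear oxygen. The target has no stereocentre, but the route passes through chromanes in which C2 and C4 are stereogenic in a 1,3-relationship across C3; both are later made sp2, so only their tolerance of the chemistry matters. Fragile elements are the electron-rich ring A (oxidised to quinones once a hydroxyl is free) and the C7 hydroxyl, a vinylogous acid para to the C4 carbonyl. Among the intermediates, the enol ether with an allylic silyloxy group is acid-labile, the cyclobutenone is sensitive to heat and nucleophiles, and the benzylic C4–O bond next to an alkoxy-rich arene ionises easily. The real difficulty is the regiodefined placement of four different neighbours on ring A, with C7–OH distinguished from three methyl ethers. The key step uses the correspondence of C5, C6, C7 and C8 (with their oxygens) to the four carbons of a squaric ester, and of O1–C8a=C4a to the O–C=C unit of a 6-metalated 3,4-dihydro-2H-pyran, so that forming the C4a–C5 bond builds ring A instead of substituting it. The C4 carbonyl makes O7 more acidic than O6, and this is the handle used at the end to tell the two squarate-derived oxygens apart.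

## Logic of the disconnections

22 to 20 (through 21): the O–CH3 bond at C6 is cut. O6 and O7 descend from the two equivalent alkoxy carbons of the four-membered ring and are carried as identical groups; differentiating them only at the end removes every protecting-group exchange. The forward step must methylate O6 and not the more acidic O7, which is why it is run on dianion 21, where O7 is the delocalised and O6 the localised oxyanion.

20 to 19: the two O–CH2Ph bonds are cut. Benzyl is chosen because it survives organolithium, heat, fluoride and oxidants and leaves without touching methyl ethers. The forward hydrogenolysis must spare the C2=C3 bond.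

19 to 18 to 17: the C2=C3 double bond and the C4 carbonyl are traced back to a cis chroman-4-ol. The C4 oxygen has to be sp3 and protected during metalation, so ring C is carried saturated and oxidised late. The forward steps must oxidise a benzylic alcohol without attacking ring A and dehydrogenate without losing ring C.

17 to 16 to 15: the O–Si bond at C4 and the O–CH3 bond at C5 are cut. This exposes the monophenol that the ring expansion delivers. The demand is only that the hindered C5 phenol be alkylated before the silyl group is removed.

15 to 12 (through 14 and 13): the C4a–C5 bond is cut and ring A is opened. All four ring A oxygens are traced back to one four-membered ring, so no aromatic substitution is needed. The forward step needs the alkenyl group, not the oxygen substituent, to turn inward when the four-membered ring opens.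

12 to 9 and 3 (through 11 and 10): the bond between the carbinol carbon and the enol ether α-carbon (future C8–C8a) and the carbinol O–CH3 bond are cut. Because 3 is symmetric, either carbonyl gives the same adduct. Capping the alkoxide as its methyl ether installs the C8 methoxy group and avoids a free tetraoxygenated hydroquinone after the ring expansion. The demand is selective metalation of 9 at the sp2 carbon next to oxygen.

9 to 8 to 7: the O–Si bond and the C4–H bond are cut, returning to the enone. The carbonyl cannot be present during lithiation. The reduction must be 1,2-selective.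

7 to 4 and 5 (through 6): the O1–C6 and C2–C3 bonds of the dihydropyranone are cut. This is a hetero-Diels–Alder disconnection that joins ring B, C2, C3, C4 and the enol ether in one operation. Racemic formation of C2 is acceptable.

3 to 1 and 2: the two ester C–O bonds are cut, giving one molecule of 1 and two molecules of 2, both commercial. The forward step only has to drive a double esterification to completion by removing water.

## Other disconnections considered

Alternative 1: The cut is O1–C8a and C4–C4a, a formal insertion of an aryne into the acyl–oxygen bond of acid A2. In the forward step CsF releases the aryne from silyl triflate A3; the carboxylate oxygen attacks the aryne carbon remote from the methoxy group, the aryl anion closes onto the carbonyl, and the four-membered intermediate collapses to the ortho-hydroxyaryl ynone A1. No ring closes; a separate 6-endo oxa-Michael closure would then give flavone A4. In its favour: mild fluoride-only conditions, high convergence, ring C formed at the correct oxidation level, and good regiocontrol from the 3-alkoxy group of the aryne. Against it here: A1, and therefore A4, carry hydrogen at C8 where the target has a methoxy group. A late C8 oxygenation of an electron-rich flavone would be needed, with competition from C3 and ring B. An aryne that already carried the C8 oxygen would be flanked by alkoxy groups on both sides and lose its regiocontrol. A3 is itself a pentasubstituted arene, and aurone formation (5-exo) competes in the closure. Comparison: on redox economy and on steps from key-step product to a flavone the alternative is the better. On structure the chosen plan is the better, because it places all four ring A oxygens unambiguously. Mechanistic security is comparable.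

Alternative 2: The cut is C4a–C4, C4–C3 and O1–C2, with CO as C4. In the forward step zerovalent palladium formed from PdCl2(PPh3)2 inserts into the C–I bond of iodophenol A6, CO insertion gives an acylpalladium species, coupling with alkyne A7 gives an ynone, and Et2NH promotes 6-endo closure to flavone A5. In its favour: three bonds and ring C in one operation, no redox adjustment, and A5 is a single hydrogenolysis away from 22 with O6 and O7 already differentiated. Against it here: A6 is a hexasubstituted benzene with five oxygens and an iodine, so the whole regiochemical problem moves into its synthesis. Oxidative addition at an electron-rich, doubly ortho-substituted iodide is expected to be slow. The free phenol can divert to aurones or to alkoxycarbonylation, and CO must be handled. Comparison: after the key step this alternative is clearly the better in step economy (one step against six), and it makes no stereocentres that are later discarded. The chosen plan is the better in how ring A is obtained. If A6 were available in a few steps, Alternative 2 would be the shorter route overall.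

Alternative 3: The cut is O1–C2 together with one O–CH3 bond of the symmetric ynone A9. In the forward step ICl activates the alkyne, an ortho methoxy oxygen attacks C2 in 6-endo fashion, and the oxonium ion loses chloromethane to give 3-iodoflavone A8. In its favour: the symmetry of ring A in A9 means either ortho methoxy gives the same product, and the benzyloxy group is fixed para to the acyl group. A9 should be reachable by lithiation of arene A10 at its only C–H and acylation. The iodine and the benzyl group of A8 could be removed together in one hydrogenolysis to give 22. Against it here: ICl can iodinate the electron-rich ring B, the iodine at C3 is not needed, and A10 is still a pentaoxygenated benzene that must be made with one oxygen differentiated. Comparison: this is probably the shortest and most convergent plan and is the better in step and redox economy. Mechanistic reliability is equal. The chosen plan is the better only in needing no preformed polyoxygenated arene, since its ring A oxygens come from squaric acid.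

Key step: step 6

Remark on the chemistry: in the ring expansion the cyclobutenone carbons map C1→C5, C2→C6, C3→C7 and C4→C8, and 12 and 15 share the cis (2R*,4R*) relationship. All sp3 intermediates are racemic and drawn as one enantiomer. The carbinol carbon of 12 is left unassigned because it becomes sp2 in step 6.

## Steps

Step 1
Reactants: 1 squaric acid; 2 benzyl alcohol
Product: 3 3,4-bis(benzyloxy)cyclobut-3-ene-1,2-dione
Conditions: BnOH (2.5 equiv), toluene, reflux, Dean–Stark removal of water
Reagents that add atoms: benzyl alcohol (second equivalent), OCc1ccccc1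
Why: Squaric acid is a strong vinylogous acid and esterifies with primary alcohols without added catalyst when water is removed (double vinylogous Fischer esterification), so two molecules of 2 are taken up with loss of two molecules of water; 3 is symmetric, which removes any regiochemical question in step 5.

Step 2
Reactants: 4 3,4-dimethoxybenzaldehyde; 5 (E)-1-methoxy-3-(trimethylsilyloxy)buta-1,3-diene
Product: 7 2-(3,4-dimethoxyphenyl)-2,3-dihydro-4H-pyran-4-one (racemic), via silyl enol ether cycloadduct 6 (not isolated)
Conditions: ZnCl2 (0.5 equiv), THF, rt; then TFA, CH2Cl2, 0 °C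
Reagents that add atoms: none
Why: Lewis-acid-promoted hetero-Diels–Alder reaction of an aromatic aldehyde with the 1-alkoxy-3-siloxydiene gives 6; acid then cleaves the silyl enol ether and eliminates methanol to the vinylogous ester 7. C2 is formed racemic, which is acceptable because it is destroyed in step 10.

Step 3
Reactants: 7 2-(3,4-dimethoxyphenyl)-2,3-dihydro-4H-pyran-4-one
Product: 8 cis-2-(3,4-dimethoxyphenyl)-3,4-dihydro-2H-pyran-4-ol (racemic)
Conditions: NaBH4, CeCl3·7H2O, MeOH, −78 → 0 °C
Reagents that add atoms: none
Why: Luche reduction: CeCl3 makes the reduction 1,2-selective on the enone; axial hydride delivery to the half-chair with the aryl group pseudo-equatorial should place the hydroxyl pseudo-equatorial, cis to the aryl group (substrate control).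

Step 4
Reactants: 8 cis-2-(3,4-dimethoxyphenyl)-3,4-dihydro-2H-pyran-4-ol
Product: 9 cis-2-(3,4-dimethoxyphenyl)-4-(triisopropylsilyloxy)-3,4-dihydro-2H-pyran (racemic)
Conditions: TIPSOTf, 2,6-lutidine, CH2Cl2, −78 → 0 °C
Reagents that add atoms: triisopropylsilyl trifluoromethanesulfonate, CC(C)[Si](OS(=O)(=O)C(F)(F)F)(C(C)C)C(C)C
Why: Buffered silylation of a secondary allylic alcohol; TIPS is chosen because, unlike benzyl or smaller silyl groups, it offers no C–H that t-BuLi removes easily, and its bulk shields C4–H.

Step 5
Reactants: 9 cis-2-(3,4-dimethoxyphenyl)-4-(triisopropylsilyloxy)-3,4-dihydro-2H-pyran; 3 3,4-bis(benzyloxy)cyclobut-3-ene-1,2-dione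
Product: 12 2,3-bis(benzyloxy)-4-[cis-2-(3,4-dimethoxyphenyl)-4-(triisopropylsilyloxy)-3,4-dihydro-2H-pyran-6-yl]-4-methoxycyclobut-2-en-1-one (racemic; carbinol carbon unassigned), via vinyllithium 10 (not isolated), via lithium alkoxide 11 (not isolated)
Conditions: t-BuLi (1.2 equiv), THF, −78 → 0 °C; cannulate into 3 (1.5 equiv), THF, −78 °C; MeOTf (2.5 equiv), −78 → 0 °C
Reagents that add atoms: methyl trifluoromethanesulfonate, COS(=O)(=O)C(F)(F)F
Why: α-Lithiation of a cyclic enol ether at the sp2 carbon next to oxygen (as with silyl-protected glycals), 1,2-addition of the vinyllithium to one of the two equivalent carbonyls of the squaric ester, and O-methylation of the tertiary lithium alkoxide by the hard electrophile MeOTf. Warming to 0 °C lets residual t-BuLi be consumed by THF, and inverse addition to excess 3 at −78 °C suppresses double addition. The new quaternary carbon is formed without control and is destroyed in step 6.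

Step 6
Reactants: 12 2,3-bis(benzyloxy)-4-[cis-2-(3,4-dimethoxyphenyl)-4-(triisopropylsilyloxy)-3,4-dihydro-2H-pyran-6-yl]-4-methoxycyclobut-2-en-1-one
Product: 15 cis-6,7-bis(benzyloxy)-2-(3,4-dimethoxyphenyl)-8-methoxy-4-(triisopropylsilyloxy)chroman-5-ol (racemic), via dienylketene 13 (not isolated), via cyclohexadienone 14 (not isolated)
Conditions: toluene (0.02 M, degassed, base-washed glassware), 110 °C
Reagents that add atoms: none
Why: Heating breaks the C1–C4 bond of the cyclobutenone by conrotatory four-electron ring opening; the methoxy donor on C4 rotates outward, so the dihydropyranyl group turns inward and lies cis to the ketene in 13. Disrotatory six-electron electrocyclisation then joins the ketene carbon to the enol ether β-carbon (the C5–C4a bond) and closes ring A as cyclohexadienone 14. Enolisation of 14 gives the phenol 15, and this aromatisation makes the sequence irreversible. The reaction is a Moore rearrangement; the closest known type is the thermal ring expansion of 4-alkenyl- and 4-aryl-4-hydroxy- or 4-alkoxycyclobutenones to hydroquinones and their monoethers. No new stereocentre survives: C4a of 14 is transient, and C2 and C4 are spectators that keep their cis relation until steps 9 and 10 remove them. The step needs torquoselectivity, secured by the outward preference of the oxygen donor on C4, and a defined constitution, secured because the two benzyloxy carbons are equivalent in 3 and the carbinol carbon can only become C8. Intramolecular capture of the ketene should outrun external nucleophiles in dilute, dry, acid-free solution. With the carbinol oxygen methylated the product is a monophenol and not an air-sensitive hydroquinone, and C8 already carries its methoxy group.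

Step 7
Reactants: 15 cis-6,7-bis(benzyloxy)-2-(3,4-dimethoxyphenyl)-8-methoxy-4-(triisopropylsilyloxy)chroman-5-ol
Product: 16 cis-6,7-bis(benzyloxy)-2-(3,4-dimethoxyphenyl)-5,8-dimethoxy-4-(triisopropylsilyloxy)chromane (racemic)
Conditions: MeI, Cs2CO3, DMF, rt
Reagents that add atoms: iodomethane, CI
Why: Williamson methylation of the only free phenol; Cs2CO3 in DMF is used because O5 is flanked by C4a and the C6 benzyloxy group. The silyl and benzyl ethers are inert.

Step 8
Reactants: 16 cis-6,7-bis(benzyloxy)-2-(3,4-dimethoxyphenyl)-5,8-dimethoxy-4-(triisopropylsilyloxy)chromane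
Product: 17 cis-6,7-bis(benzyloxy)-2-(3,4-dimethoxyphenyl)-5,8-dimethoxychroman-4-ol (racemic)
Conditions: TBAF, THF, 0 °C → rt
Reagents that add atoms: none
Why: Fluoride cleavage of the secondary silyl ether; the non-acidic conditions avoid ionisation of the benzylic C4–O bond, which is ortho and para to alkoxy groups.

Step 9
Reactants: 17 cis-6,7-bis(benzyloxy)-2-(3,4-dimethoxyphenyl)-5,8-dimethoxychroman-4-ol
Product: 18 6,7-bis(benzyloxy)-2-(3,4-dimethoxyphenyl)-5,8-dimethoxychroman-4-one (racemic)
Conditions: DMP (1,1,1-triacetoxy-1,1-dihydro-1,2-benziodoxol-3(1H)-one), NaHCO3, CH2Cl2, 0 °C → rt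
Reagents that add atoms: none
Why: Periodinane oxidation of a secondary benzylic alcohol to the aryl ketone under buffered conditions; no free phenol is present, so ring A should not be attacked. The C4 stereocentre disappears.

Step 10
Reactants: 18 6,7-bis(benzyloxy)-2-(3,4-dimethoxyphenyl)-5,8-dimethoxychroman-4-one
Product: 19 6,7-bis(benzyloxy)-2-(3,4-dimethoxyphenyl)-5,8-dimethoxy-4H-chromen-4-one
Conditions: I2 (0.1 equiv), DMSO, 120 °C
Reagents that add atoms: none
Why: Iodine-catalysed dehydrogenation of a flavanone: α-iodination through the enol, loss of HI to the chromone, and reoxidation of HI by DMSO. Any 2'-hydroxychalcone formed by ring opening recloses to the same flavone; the C2 stereocentre disappears.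

Step 11
Reactants: 19 6,7-bis(benzyloxy)-2-(3,4-dimethoxyphenyl)-5,8-dimethoxy-4H-chromen-4-one
Product: 20 2-(3,4-dimethoxyphenyl)-6,7-dihydroxy-5,8-dimethoxy-4H-chromen-4-one
Conditions: H2 (1 atm), 10% Pd/C, EtOAc–MeOH, rt
Reagents that add atoms: none
Why: Hydrogenolysis of two aryl benzyl ethers; methyl ethers are inert and the C2=C3 bond of the chromone is reduced much more slowly, so the reaction is stopped after uptake of two equivalents. The catechol is used directly because it is prone to air oxidation.

Step 12
Reactants: 20 2-(3,4-dimethoxyphenyl)-6,7-dihydroxy-5,8-dimethoxy-4H-chromen-4-one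
Product: 22 2-(3,4-dimethoxyphenyl)-7-hydroxy-5,6,8-trimethoxy-4H-chromen-4-one (target), via disodium catecholate 21 (not isolated)
Conditions: NaH (2.2 equiv), DMF, 0 °C; MeI (1.0 equiv), 0 °C → rt; aq. HCl
Reagents that add atoms: iodomethane, CI
Why: Regioselective mono-O-alkylation of a catecholate dianion: in 21 the O7 oxyanion is delocalised into the C4 carbonyl while O6 is not, so one equivalent of MeI should alkylate the more basic O6. This is the known behaviour of catecholate dianions carrying an acceptor group; the remaining O7 phenoxide is protonated on work-up.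

## Compound list

1 | squaric acid (3,4-dihydroxycyclobut-3-ene-1,2-dione) | O=c1c(O)c(O)c1=O | starting material
2 | benzyl alcohol | OCc1ccccc1 | starting material
3 | 3,4-bis(benzyloxy)cyclobut-3-ene-1,2-dione | O=C1C(=O)C(OCc2ccccc2)=C1OCc1ccccc1 | intermediate
4 | 3,4-dimethoxybenzaldehyde | COc1ccc(C=O)cc1OC | starting material
5 | (E)-1-methoxy-3-(trimethylsilyloxy)buta-1,3-diene | CO/C=C/C(=C)O[Si](C)(C)C | starting material
6 | 2-(3,4-dimethoxyphenyl)-6-methoxy-4-(trimethylsilyloxy)-3,6-dihydro-2H-pyran (diastereomer mixture) | COc1ccc(C2CC(O[Si](C)(C)C)=CC(OC)O2)cc1OC | intermediate (not isolated)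
7 | 2-(3,4-dimethoxyphenyl)-2,3-dihydro-4H-pyran-4-one (racemic) | COc1ccc(C2CC(=O)C=CO2)cc1OC | intermediate
8 | cis-2-(3,4-dimethoxyphenyl)-3,4-dihydro-2H-pyran-4-ol (racemic, one enantiomer drawn) | COc1ccc([C@H]2C[C@@H](O)C=CO2)cc1OC | intermediate
9 | cis-2-(3,4-dimethoxyphenyl)-4-(triisopropylsilyloxy)-3,4-dihydro-2H-pyran (racemic) | COc1ccc([C@H]2C[C@@H](O[Si](C(C)C)(C(C)C)C(C)C)C=CO2)cc1OC | intermediate
10 | [cis-2-(3,4-dimethoxyphenyl)-4-(triisopropylsilyloxy)-3,4-dihydro-2H-pyran-6-yl]lithium | COc1ccc([C@H]2C[C@@H](O[Si](C(C)C)(C(C)C)C(C)C)C=C([Li])O2)cc1OC | intermediate (not isolated)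
11 | lithium alkoxide of 2,3-bis(benzyloxy)-4-hydroxy-4-[cis-2-(3,4-dimethoxyphenyl)-4-(triisopropylsilyloxy)-3,4-dihydro-2H-pyran-6-yl]cyclobut-2-en-1-one | COc1ccc([C@H]2C[C@@H](O[Si](C(C)C)(C(C)C)C(C)C)C=C(C3(O[Li])C(OCc4ccccc4)=C(OCc4ccccc4)C3=O)O2)cc1OC | intermediate (not isolated)
12 | 2,3-bis(benzyloxy)-4-[cis-2-(3,4-dimethoxyphenyl)-4-(triisopropylsilyloxy)-3,4-dihydro-2H-pyran-6-yl]-4-methoxycyclobut-2-en-1-one (racemic, carbinol carbon unassigned) | COc1ccc([C@H]2C[C@@H](O[Si](C(C)C)(C(C)C)C(C)C)C=C(C3(OC)C(OCc4ccccc4)=C(OCc4ccccc4)C3=O)O2)cc1OC | intermediate (key-step precursor)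
13 | (3Z)-2,3-bis(benzyloxy)-4-[cis-2-(3,4-dimethoxyphenyl)-4-(triisopropylsilyloxy)-3,4-dihydro-2H-pyran-6-yl]-4-methoxybuta-1,3-dien-1-one | COc1ccc([C@H]2C[C@@H](O[Si](C(C)C)(C(C)C)C(C)C)C=C(/C(OC)=C(OCc3ccccc3)\C(OCc3ccccc3)=C=O)O2)cc1OC | intermediate (not isolated)
14 | cis-6,7-bis(benzyloxy)-2-(3,4-dimethoxyphenyl)-8-methoxy-4-(triisopropylsilyloxy)-3,4-dihydro-2H-chromen-5(4aH)-one (C4a unassigned) | COc1ccc([C@H]2C[C@@H](O[Si](C(C)C)(C(C)C)C(C)C)C3C(=O)C(OCc4ccccc4)=C(OCc4ccccc4)C(OC)=C3O2)cc1OC | intermediate (not isolated)
15 | cis-6,7-bis(benzyloxy)-2-(3,4-dimethoxyphenyl)-8-methoxy-4-(triisopropylsilyloxy)chroman-5-ol (racemic) | COc1ccc([C@H]2C[C@@H](O[Si](C(C)C)(C(C)C)C(C)C)c3c(O)c(OCc4ccccc4)c(OCc4ccccc4)c(OC)c3O2)cc1OC | intermediate (key-step product)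
16 | cis-6,7-bis(benzyloxy)-2-(3,4-dimethoxyphenyl)-5,8-dimethoxy-4-(triisopropylsilyloxy)chromane (racemic) | COc1ccc([C@H]2C[C@@H](O[Si](C(C)C)(C(C)C)C(C)C)c3c(OC)c(OCc4ccccc4)c(OCc4ccccc4)c(OC)c3O2)cc1OC | intermediate
17 | cis-6,7-bis(benzyloxy)-2-(3,4-dimethoxyphenyl)-5,8-dimethoxychroman-4-ol (racemic) | COc1ccc([C@H]2C[C@@H](O)c3c(OC)c(OCc4ccccc4)c(OCc4ccccc4)c(OC)c3O2)cc1OC | intermediate
18 | 6,7-bis(benzyloxy)-2-(3,4-dimethoxyphenyl)-5,8-dimethoxychroman-4-one (racemic) | COc1ccc(C2CC(=O)c3c(OC)c(OCc4ccccc4)c(OCc4ccccc4)c(OC)c3O2)cc1OC | intermediate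
19 | 6,7-bis(benzyloxy)-2-(3,4-dimethoxyphenyl)-5,8-dimethoxy-4H-chromen-4-one | COc1ccc(-c2cc(=O)c3c(OC)c(OCc4ccccc4)c(OCc4ccccc4)c(OC)c3o2)cc1OC | intermediate
20 | 2-(3,4-dimethoxyphenyl)-6,7-dihydroxy-5,8-dimethoxy-4H-chromen-4-one | COc1ccc(-c2cc(=O)c3c(OC)c(O)c(O)c(OC)c3o2)cc1OC | intermediate
21 | disodium 2-(3,4-dimethoxyphenyl)-5,8-dimethoxy-4-oxo-4H-chromene-6,7-diolate | COc1ccc(-c2cc(=O)c3c(OC)c([O-])c([O-])c(OC)c3o2)cc1OC.[Na+].[Na+] | intermediate (not isolated)
22 | 2-(3,4-dimethoxyphenyl)-7-hydroxy-5,6,8-trimethoxy-4H-chromen-4-one | COc1ccc(-c2cc(=O)c3c(OC)c(OC)c(O)c(OC)c3o2)cc1OC | target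

## Step count and least certain steps

Total: 12 steps. Longest linear sequence: 11 steps (4 to 22, steps 2 to 12); step 1 is a one-step branch.

Step 6 (key step). The most likely failure is decomposition of the free phenol once it has formed. The new C5 hydroxyl sits ortho to the benzylic silyloxy group, so triisopropylsilanol can be expelled through an ortho-quinone methide at 110 °C, and the pentaoxygenated ring can autoxidise during work-up. A second risk is slow electrocyclisation at the hindered enol ether carbon, which leaves the ketene open to dimerisation. The fallback uses the parent form of the rearrangement and makes a quinone, not a phenol, the first ring A compound to be isolated. It sets out from 11, which is not methylated but quenched at −78 °C with aqueous NH4Cl to give 2,3-bis(benzyloxy)-4-hydroxy-4-[cis-2-(3,4-dimethoxyphenyl)-4-(triisopropylsilyloxy)-3,4-dihydro-2H-pyran-6-yl]cyclobut-2-en-1-one F1. Thermolysis of F1 in degassed toluene should give cis-6,7-bis(benzyloxy)-2-(3,4-dimethoxyphenyl)-4-(triisopropylsilyloxy)chromane-5,8-diol F2. F2 is not purified; on cooling it is oxidised with Ag2O to cis-6,7-bis(benzyloxy)-2-(3,4-dimethoxyphenyl)-4-(triisopropylsilyloxy)-3,4-dihydro-2H-chromene-5,8-dione F3. F3 has no phenolic hydroxyl, so it should tolerate chromatography without ionisation at C4 or further oxidation. The thermal stage itself is not made milder. Reduction of F3 with aqueous Na2S2O4 back to F2, then immediate double methylation under argon (MeI, Cs2CO3, DMF, rt), returns to the route at 16.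

Step 5. The risk is competing deprotonation by t-BuLi at the benzylic C2–H (an α-oxygenated benzylic position) or ortho to a methoxy group of ring B, giving regioisomeric organolithiums; double addition to 3 is a lesser risk. The fallback replaces C–H lithiation by sulfone chemistry and sets out from 9. Addition of benzenesulfinic acid across the enol ether (CH2Cl2, rt, no Lewis acid) should give 2-(3,4-dimethoxyphenyl)-6-(phenylsulfonyl)-4-(triisopropylsilyloxy)tetrahydro-2H-pyran F4. Its α-sulfonyl, α-oxy C–H is by far the most acidic site, so n-BuLi at −78 °C, addition to 3 and capping with MeOTf should give 2,3-bis(benzyloxy)-4-[6-(3,4-dimethoxyphenyl)-2-(phenylsulfonyl)-4-(triisopropylsilyloxy)tetrahydro-2H-pyran-2-yl]-4-methoxycyclobut-2-en-1-one F5. Elimination of benzenesulfinic acid from F5 (MgBr2·OEt2, Et3N, THF) restores the enol ether and returns to the route at 12.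

Step 12. The risk is imperfect site selectivity between O6 and O7, and over-methylation, at the last step; the target is the more acidic phenol and should be separable from less acidic by-products by extraction into aqueous Na2CO3. The fallback uses the opposite, well-established selectivity and sets out from 20. Benzylation of the more acidic hydroxyl (BnBr 1.05 equiv, KHCO3, DMF, 40 °C) should give 7-(benzyloxy)-2-(3,4-dimethoxyphenyl)-6-hydroxy-5,8-dimethoxy-4H-chromen-4-one F6. Methylation (MeI, K2CO3, acetone) gives 7-(benzyloxy)-2-(3,4-dimethoxyphenyl)-5,6,8-trimethoxy-4H-chromen-4-one F7, and hydrogenolysis (H2, Pd/C) returns to the route at 22.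

Step 10. The risk is ether cleavage by the HI formed at 120 °C (the C5 methoxy group peri to the carbonyl and the benzyl ethers), or incomplete dehydrogenation with accumulation of ring-opened chalcone. The fallback sets out from 18. Soft enolisation (TMSOTf, Et3N, CH2Cl2, 0 °C) should give [6,7-bis(benzyloxy)-2-(3,4-dimethoxyphenyl)-5,8-dimethoxy-2H-chromen-4-yl]oxy-trimethylsilane F8. Saegusa–Ito oxidation of F8 with Pd(OAc)2 in MeCN at room temperature returns to the route at 19.

## Further compounds

F1 | step 6 | 2,3-bis(benzyloxy)-4-hydroxy-4-[cis-2-(3,4-dimethoxyphenyl)-4-(triisopropylsilyloxy)-3,4-dihydro-2H-pyran-6-yl]cyclobut-2-en-1-one (racemic, carbinol carbon unassigned) | COc1ccc([C@H]2C[C@@H](O[Si](C(C)C)(C(C)C)C(C)C)C=C(C3(O)C(OCc4ccccc4)=C(OCc4ccccc4)C3=O)O2)cc1OC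
F2 | step 6 | cis-6,7-bis(benzyloxy)-2-(3,4-dimethoxyphenyl)-4-(triisopropylsilyloxy)chromane-5,8-diol (racemic) | COc1ccc([C@H]2C[C@@H](O[Si](C(C)C)(C(C)C)C(C)C)c3c(O)c(OCc4ccccc4)c(OCc4ccccc4)c(O)c3O2)cc1OC
F3 | step 6 | cis-6,7-bis(benzyloxy)-2-(3,4-dimethoxyphenyl)-4-(triisopropylsilyloxy)-3,4-dihydro-2H-chromene-5,8-dione (racemic) | COc1ccc([C@H]2C[C@@H](O[Si](C(C)C)(C(C)C)C(C)C)C3=C(O2)C(=O)C(OCc4ccccc4)=C(OCc4ccccc4)C3=O)cc1OC
F4 | step 5 | 2-(3,4-dimethoxyphenyl)-6-(phenylsulfonyl)-4-(triisopropylsilyloxy)tetrahydro-2H-pyran (2,4-cis, sulfonyl carbon unassigned) | COc1ccc([C@H]2C[C@@H](O[Si](C(C)C)(C(C)C)C(C)C)CC(S(=O)(=O)c3ccccc3)O2)cc1OC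
F5 | step 5 | 2,3-bis(benzyloxy)-4-[6-(3,4-dimethoxyphenyl)-2-(phenylsulfonyl)-4-(triisopropylsilyloxy)tetrahydro-2H-pyran-2-yl]-4-methoxycyclobut-2-en-1-one (diastereomer mixture) | COc1ccc([C@H]2C[C@@H](O[Si](C(C)C)(C(C)C)C(C)C)CC(S(=O)(=O)c3ccccc3)(C3(OC)C(OCc4ccccc4)=C(OCc4ccccc4)C3=O)O2)cc1OC
F6 | step 12 | 7-(benzyloxy)-2-(3,4-dimethoxyphenyl)-6-hydroxy-5,8-dimethoxy-4H-chromen-4-one | COc1ccc(-c2cc(=O)c3c(OC)c(O)c(OCc4ccccc4)c(OC)c3o2)cc1OC
F7 | step 12 | 7-(benzyloxy)-2-(3,4-dimethoxyphenyl)-5,6,8-trimethoxy-4H-chromen-4-one | COc1ccc(-c2cc(=O)c3c(OC)c(OC)c(OCc4ccccc4)c(OC)c3o2)cc1OC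
F8 | step 10 | [6,7-bis(benzyloxy)-2-(3,4-dimethoxyphenyl)-5,8-dimethoxy-2H-chromen-4-yl]oxy-trimethylsilane (racemic) | COc1ccc(C2C=C(O[Si](C)(C)C)c3c(OC)c(OCc4ccccc4)c(OCc4ccccc4)c(OC)c3O2)cc1OC
A1 | alternative 1 | 1-[4-(benzyloxy)-2-hydroxy-5,6-dimethoxyphenyl]-3-(3,4-dimethoxyphenyl)prop-2-yn-1-one | COc1ccc(C#CC(=O)c2c(O)cc(OCc3ccccc3)c(OC)c2OC)cc1OC
A2 | alternative 1 | 3-(3,4-dimethoxyphenyl)prop-2-ynoic acid | COc1ccc(C#CC(=O)O)cc1OC
A3 | alternative 1 | 5-(benzyloxy)-3,4-dimethoxy-2-(trimethylsilyl)phenyl trifluoromethanesulfonate | COc1c(OC)c(OCc2ccccc2)cc(OS(=O)(=O)C(F)(F)F)c1[Si](C)(C)C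
A4 | alternative 1 | 7-(benzyloxy)-2-(3,4-dimethoxyphenyl)-5,6-dimethoxy-4H-chromen-4-one | COc1ccc(-c2cc(=O)c3c(OC)c(OC)c(OCc4ccccc4)cc3o2)cc1OC
A5 | alternative 2 | 7-(benzyloxy)-2-(3,4-dimethoxyphenyl)-5,6,8-trimethoxy-4H-chromen-4-one | COc1ccc(-c2cc(=O)c3c(OC)c(OC)c(OCc4ccccc4)c(OC)c3o2)cc1OC
A6 | alternative 2 | 3-(benzyloxy)-6-iodo-2,4,5-trimethoxyphenol | COc1c(O)c(I)c(OC)c(OC)c1OCc1ccccc1
A7 | alternative 2 | 4-ethynyl-1,2-dimethoxybenzene | COc1ccc(C#C)cc1OC
A8 | alternative 3 | 7-(benzyloxy)-2-(3,4-dimethoxyphenyl)-3-iodo-5,6,8-trimethoxy-4H-chromen-4-one | COc1ccc(-c2oc3c(OC)c(OCc4ccccc4)c(OC)c(OC)c3c(=O)c2I)cc1OC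
A9 | alternative 3 | 1-[4-(benzyloxy)-2,3,5,6-tetramethoxyphenyl]-3-(3,4-dimethoxyphenyl)prop-2-yn-1-one | COc1ccc(C#CC(=O)c2c(OC)c(OC)c(OCc3ccccc3)c(OC)c2OC)cc1OC
A10 | alternative 3 | 3-(benzyloxy)-1,2,4,5-tetramethoxybenzene | COc1cc(OC)c(OC)c(OCc2ccccc2)c1OC
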